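Everything rests on the C14–C15 single bond of the polyene (carotenoid numbering: ring C1–C6, chain C7–C15, then C15'–C8' to the aldehyde). The key step is a three-component methylalumination/cross-coupling: terminal enyne 13, which lacks the methyl on C13, is syn-carbometalated with Me3Al under zirconium catalysis and the C14 alkenylalane is joined under palladium catalysis to the C15 alkenyl chloride 19. One operation installs the C13 methyl, fixes the E geometry of the trisubstituted C13=C14 olefin and forms C14–C15, giving the complete C30 skeleton. The step exploits the (E)-C13(CH3)=C14H unit flanking the junction, which is a latent terminal alkyne; the cyclohexene ring stereocentres derive from (R)-α-ionone.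

Key step: step 11

Remark: (R)-α-ionone is taken as a purchasable single enantiomer; C8' is carried at the alcohol oxidation level through the coupling and oxidised last.

Step 1
Reactants: 1 (3E)-4-[(1R)-2,6,6-trimethylcyclohex-2-en-1-yl]but-3-en-2-one [(R)-α-ionone]
Product: 3 (6R)-6-[(1E)-but-1-en-3-yn-1-yl]-1,5,5-trimethylcyclohex-1-ene, via enol phosphate 2 (not isolated)
Conditions: LiN(i-Pr)2 (1.1 equiv), THF, −78 °C; ClP(O)(OEt)2, −78 to 23 °C; LiN(i-Pr)2 (2.3 equiv), −78 to 23 °C; aq. NH4Cl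
Reagents that add atoms: none
Why: The methyl ketone is turned into the terminal alkyne through its enol phosphate 2 by base-induced elimination of diethyl phosphate (enol phosphate route to alkynes); LiN(i-Pr)2 at −78 °C removes a methyl proton and not the C6–H, so the existing stereocentre should be kept.

Step 2
Reactants: 3 (6R)-6-[(1E)-but-1-en-3-yn-1-yl]-1,5,5-trimethylcyclohex-1-ene
Product: 4 (4R)-4-[(1E)-but-1-en-3-yn-1-yl]-3,5,5-trimethylcyclohex-2-en-1-one
Conditions: Rh2(cap)4 (dirhodium tetracaprolactamate, 1 mol %), 70% aq. t-BuOOH (5 equiv), ClCH2CH2Cl, 40 °C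
Reagents that add atoms: tert-butyl hydroperoxide, CC(C)(C)OO
Why: Allylic C–H oxidation (dirhodium caprolactamate/t-BuOOH) should take the only secondary allylic CH2 (C3) to the enone, because the competing C6–H is tertiary, flanked by the gem-dimethyl carbon and poorly aligned with the ring π bond.

Step 3
Reactants: 4 (4R)-4-[(1E)-but-1-en-3-yn-1-yl]-3,5,5-trimethylcyclohex-2-en-1-one
Product: 5 (1R,4R)-4-[(1E)-but-1-en-3-yn-1-yl]-3,5,5-trimethylcyclohex-2-en-1-ol (3,6-trans)
Conditions: LiBH(s-Bu)3 (1.2 equiv), THF, −78 °C; then H2O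
Reagents that add atoms: none
Why: 1,2-Reduction with a bulky borohydride should occur anti to the axial methyl on C1 (the β,β-disubstituted enone resists 1,4-addition), which sets C3 as R, trans to the C6 side chain, by substrate control.

Step 4
Reactants: 5 (1R,4R)-4-[(1E)-but-1-en-3-yn-1-yl]-3,5,5-trimethylcyclohex-2-en-1-ol
Product: 7 (1S,4R)-4-[(1E)-but-1-en-3-yn-1-yl]-3,5,5-trimethylcyclohex-2-en-1-ol (3,6-cis), via 4-nitrobenzoate 6 (not isolated)
Conditions: 4-O2NC6H4CO2H, PPh3, DIAD, THF, 0 to 23 °C; then K2CO3 (cat.), MeOH, 23 °C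
Reagents that add atoms: 4-nitrobenzoic acid, O=C(O)c1ccc(cc1)[N+](=O)[O-]
Why: Mitsunobu reaction: SN2 displacement of the activated hydroxyl by 4-nitrobenzoate inverts C3 to S (the new C3–O oxygen comes from the acid), and methanolysis of ester 6 frees the 3,6-cis alcohol.

Step 5
Reactants: 8 (E)-1,2-dichloroethene; 9 ethynyltrimethylsilane
Product: 10 [(3E)-4-chlorobut-3-en-1-yn-1-yl]trimethylsilane
Conditions: 8 (5 equiv), Pd(PPh3)4 (3 mol %), CuI (6 mol %), n-BuNH2, Et2O, 23 °C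
Reagents that add atoms: none
Why: Sonogashira coupling with retention of the E geometry; the excess of 8 should hold the reaction at mono-alkynylation.

Step 6
Reactants: 7 (1S,4R)-4-[(1E)-but-1-en-3-yn-1-yl]-3,5,5-trimethylcyclohex-2-en-1-ol; 10 [(3E)-4-chlorobut-3-en-1-yn-1-yl]trimethylsilane
Product: 12 (1S,4R)-3,5,5-trimethyl-4-[(1E,3E,5E)-3-methyl-8-(trimethylsilyl)octa-1,3,5-trien-7-yn-1-yl]cyclohex-2-en-1-ol, via alkenylalane 11 (not isolated)
Conditions: Me3Al (3 equiv), Cp2ZrCl2 (25 mol %), ClCH2CH2Cl, 23 °C; evaporation; then 10, Pd(PPh3)4 (5 mol %), ZnCl2 (cat.), THF, 23 °C; aq. KNaC4H4O6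
Reagents that add atoms: trimethylaluminium, C[Al](C)C
Why: Negishi zirconium-catalysed methylalumination adds CH3 and Al syn across the terminal alkyne (CH3 to the internal carbon), and palladium-catalysed alkenyl–alkenyl coupling of alane 11 with the activated chloride 10 then proceeds with retention, giving the 9E,11E triene while the hydroxyl is carried as its dimethylaluminium alkoxide.

Step 7
Reactants: 12 (1S,4R)-3,5,5-trimethyl-4-[(1E,3E,5E)-3-methyl-8-(trimethylsilyl)octa-1,3,5-trien-7-yn-1-yl]cyclohex-2-en-1-ol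
Product: 13 (1S,4R)-3,5,5-trimethyl-4-[(1E,3E,5E)-3-methylocta-1,3,5-trien-7-yn-1-yl]cyclohex-2-en-1-ol
Conditions: K2CO3 (cat.), MeOH, 23 °C
Reagents that add atoms: none
Why: Methoxide-induced protodesilylation of the alkynylsilane leaves the polyene and the carbinol untouched.

Step 8
Reactants: 14 prop-2-yn-1-ol; 10 [(3E)-4-chlorobut-3-en-1-yn-1-yl]trimethylsilane
Product: 16 (2E,4E)-2-methyl-7-(trimethylsilyl)hepta-2,4-dien-6-yn-1-ol, via alkenylalane 15 (not isolated)
Conditions: Me3Al (3 equiv), Cp2ZrCl2 (25 mol %), ClCH2CH2Cl, 0 to 23 °C; evaporation; then 10, Pd(PPh3)4 (5 mol %), ZnCl2 (cat.), THF, 23 °C; aq. KNaC4H4O6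
Reagents that add atoms: trimethylaluminium, C[Al](C)C
Why: The same Negishi methylalumination/cross-coupling tandem on propargyl alcohol sets the (E)-C9'(CH3)=C10' olefin by syn addition and joins it to the chloroenyne with retention.

Step 9
Reactants: 16 (2E,4E)-2-methyl-7-(trimethylsilyl)hepta-2,4-dien-6-yn-1-ol
Product: 17 (2E,4E)-2-methylhepta-2,4-dien-6-yn-1-ol
Conditions: K2CO3 (cat.), MeOH, 23 °C
Reagents that add atoms: none
Why: Methoxide-induced protodesilylation of the alkynylsilane.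

Step 10
Reactants: 17 (2E,4E)-2-methylhepta-2,4-dien-6-yn-1-ol; 8 (E)-1,2-dichloroethene
Product: 19 (2E,4E,6E,8E)-9-chloro-2,6-dimethylnona-2,4,6,8-tetraen-1-ol, via alkenylalane 18 (not isolated)
Conditions: Me3Al (3 equiv), Cp2ZrCl2 (25 mol %), ClCH2CH2Cl, 23 °C; evaporation; then 8 (10 equiv), Pd(PPh3)4 (5 mol %), THF, 23 °C; aq. KNaC4H4O6
Reagents that add atoms: trimethylaluminium, C[Al](C)C
Why: Methylalumination/cross-coupling tandem as before (syn addition sets the E-C13'(CH3)=C14' olefin); the large excess of 8 and the low reactivity of the product chloride towards Pd(PPh3)4 should stop the coupling after one C–Cl bond.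

Step 11
Reactants: 13 (1S,4R)-3,5,5-trimethyl-4-[(1E,3E,5E)-3-methylocta-1,3,5-trien-7-yn-1-yl]cyclohex-2-en-1-ol; 19 (2E,4E,6E,8E)-9-chloro-2,6-dimethylnona-2,4,6,8-tetraen-1-ol
Product: 22 (1S,4R)-4-[(1E,3E,5E,7E,9E,11E,13E,15E)-17-hydroxy-3,7,12,16-tetramethylheptadeca-1,3,5,7,9,11,13,15-octaen-1-yl]-3,5,5-trimethylcyclohex-2-en-1-ol, via alkenylalane 20 (not isolated), via aluminium alkoxide 21 (not isolated)
Conditions: 13: Me3Al (3 equiv), Cp2ZrCl2 (25 mol %), ClCH2CH2Cl, 23 °C, then evaporation; 19: Me3Al (1 equiv), THF, 0 °C; both combined, Pd(P(t-Bu)3)2 (5 mol %), ZnCl2 (cat.), THF, 23–40 °C, dark; aq. KNaC4H4O6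
Reagents that add atoms: trimethylaluminium, C[Al](C)C
Why: Zirconium-catalysed syn-carboalumination of the terminal alkyne of 13 places CH3 on the internal carbon C13 and aluminium on C14 (alane 20); transmetalation from aluminium through zinc to palladium and reductive elimination with the alkenylpalladium chloride, formed by oxidative addition of zerovalent palladium into the C15–Cl bond of 21, forge C14–C15 with retention at both olefins. The closest known reaction type is the Negishi methylalumination/cross-coupling tandem used to assemble isoprenoid polyenes, carotenoids included. No ring is closed and no stereocentre is formed; the E geometry of C13=C14 is controlled by the syn addition and that of C15=C15' by the (E)-chloride. The step needs regioselective methylmetalation (secured by the terminal, conjugated alkyne), activation of an unactivated alkenyl chloride (secured by the electron-rich, bulky phosphine) and tolerance of two hydroxyls (secured by carrying both as dimethylaluminium alkoxides). The C3 and C6 stereocentres are not touched.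

Step 12
Reactants: 22 (1S,4R)-4-[(1E,3E,5E,7E,9E,11E,13E,15E)-17-hydroxy-3,7,12,16-tetramethylheptadeca-1,3,5,7,9,11,13,15-octaen-1-yl]-3,5,5-trimethylcyclohex-2-en-1-ol
Product: 23 (2E,4E,6E,8E,10E,12E,14E,16E)-17-[(1R,4S)-4-hydroxy-2,6,6-trimethylcyclohex-2-en-1-yl]-2,6,11,15-tetramethylheptadeca-2,4,6,8,10,12,14,16-octaenal
Conditions: MnO2 (activated, 10 equiv), CH2Cl2, 0 °C, dark, stopped when 22 is consumed
Reagents that add atoms: none
Why: Allylic oxidation with MnO2 should convert the primary alcohol conjugated with the octaene much faster than the isolated secondary ring allylic alcohol, so that limited oxidant, low temperature and short contact should stop at the hydroxy aldehyde.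

Compound list
1 | (3E)-4-[(1R)-2,6,6-trimethylcyclohex-2-en-1-yl]but-3-en-2-one [(R)-α-ionone] | CC1=CCCC(C)(C)[C@H]1/C=C/C(C)=O | starting material
2 | diethyl (3E)-4-[(1R)-2,6,6-trimethylcyclohex-2-en-1-yl]buta-1,3-dien-2-yl phosphate | CC1=CCCC(C)(C)[C@H]1/C=C/C(=C)OP(=O)(OCC)OCC | intermediate (not isolated)
3 | (6R)-6-[(1E)-but-1-en-3-yn-1-yl]-1,5,5-trimethylcyclohex-1-ene | CC1=CCCC(C)(C)[C@H]1/C=C/C#C | intermediate
4 | (4R)-4-[(1E)-but-1-en-3-yn-1-yl]-3,5,5-trimethylcyclohex-2-en-1-one | CC1=CC(=O)CC(C)(C)[C@H]1/C=C/C#C | intermediate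
5 | (1R,4R)-4-[(1E)-but-1-en-3-yn-1-yl]-3,5,5-trimethylcyclohex-2-en-1-ol | CC1=C[C@H](O)CC(C)(C)[C@H]1/C=C/C#C | intermediate
6 | (1S,4R)-4-[(1E)-but-1-en-3-yn-1-yl]-3,5,5-trimethylcyclohex-2-en-1-yl 4-nitrobenzoate | CC1=C[C@@H](OC(=O)c2ccc(cc2)[N+](=O)[O-])CC(C)(C)[C@H]1/C=C/C#C | intermediate (not isolated)
7 | (1S,4R)-4-[(1E)-but-1-en-3-yn-1-yl]-3,5,5-trimethylcyclohex-2-en-1-ol | CC1=C[C@@H](O)CC(C)(C)[C@H]1/C=C/C#C | intermediate
8 | (E)-1,2-dichloroethene | Cl/C=C/Cl | starting material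
9 | ethynyltrimethylsilane | C#C[Si](C)(C)C | starting material
10 | [(3E)-4-chlorobut-3-en-1-yn-1-yl]trimethylsilane | Cl/C=C/C#C[Si](C)(C)C | intermediate
11 | dimethylaluminium (1S,4R)-4-[(1E,3E)-4-(dimethylalumanyl)-3-methylbuta-1,3-dien-1-yl]-3,5,5-trimethylcyclohex-2-en-1-olate | CC1=C[C@@H](O[Al](C)C)CC(C)(C)[C@H]1/C=C/C(C)=C/[Al](C)C | intermediate (not isolated)
12 | (1S,4R)-3,5,5-trimethyl-4-[(1E,3E,5E)-3-methyl-8-(trimethylsilyl)octa-1,3,5-trien-7-yn-1-yl]cyclohex-2-en-1-ol | CC1=C[C@@H](O)CC(C)(C)[C@H]1/C=C/C(C)=C/C=C/C#C[Si](C)(C)C | intermediate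
13 | (1S,4R)-3,5,5-trimethyl-4-[(1E,3E,5E)-3-methylocta-1,3,5-trien-7-yn-1-yl]cyclohex-2-en-1-ol | CC1=C[C@@H](O)CC(C)(C)[C@H]1/C=C/C(C)=C/C=C/C#C | intermediate
14 | prop-2-yn-1-ol | C#CCO | starting material
15 | dimethylaluminium (2E)-3-(dimethylalumanyl)-2-methylprop-2-en-1-olate | C[Al](C)OC/C(C)=C/[Al](C)C | intermediate (not isolated)
16 | (2E,4E)-2-methyl-7-(trimethylsilyl)hepta-2,4-dien-6-yn-1-ol | OC/C(C)=C/C=C/C#C[Si](C)(C)C | intermediate
17 | (2E,4E)-2-methylhepta-2,4-dien-6-yn-1-ol | OC/C(C)=C/C=C/C#C | intermediate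
18 | dimethylaluminium (2E,4E,6E)-7-(dimethylalumanyl)-2,6-dimethylhepta-2,4,6-trien-1-olate | C[Al](C)OC/C(C)=C/C=C/C(C)=C/[Al](C)C | intermediate (not isolated)
19 | (2E,4E,6E,8E)-9-chloro-2,6-dimethylnona-2,4,6,8-tetraen-1-ol | OC/C(C)=C/C=C/C(C)=C/C=C/Cl | intermediate
20 | dimethylaluminium (1S,4R)-4-[(1E,3E,5E,7E)-8-(dimethylalumanyl)-3,7-dimethylocta-1,3,5,7-tetraen-1-yl]-3,5,5-trimethylcyclohex-2-en-1-olate | CC1=C[C@@H](O[Al](C)C)CC(C)(C)[C@H]1/C=C/C(C)=C/C=C/C(C)=C/[Al](C)C | intermediate (not isolated)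
21 | dimethylaluminium (2E,4E,6E,8E)-9-chloro-2,6-dimethylnona-2,4,6,8-tetraen-1-olate | C[Al](C)OC/C(C)=C/C=C/C(C)=C/C=C/Cl | intermediate (not isolated)
22 | (1S,4R)-4-[(1E,3E,5E,7E,9E,11E,13E,15E)-17-hydroxy-3,7,12,16-tetramethylheptadeca-1,3,5,7,9,11,13,15-octaen-1-yl]-3,5,5-trimethylcyclohex-2-en-1-ol | CC1=C[C@@H](O)CC(C)(C)[C@H]1/C=C/C(C)=C/C=C/C(C)=C/C=C/C=C(C)/C=C/C=C(\C)CO | intermediate
23 | (2E,4E,6E,8E,10E,12E,14E,16E)-17-[(1R,4S)-4-hydroxy-2,6,6-trimethylcyclohex-2-en-1-yl]-2,6,11,15-tetramethylheptadeca-2,4,6,8,10,12,14,16-octaenal | CC1=C[C@@H](O)CC(C)(C)[C@H]1/C=C/C(C)=C/C=C/C(C)=C/C=C/C=C(C)/C=C/C=C(\C)C=O | target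

Total step count: 12
Longest linear sequence: 8 steps (steps 1, 2, 3, 4, 6, 7, 11, 12)

Steps most likely to fail

Step 2. Hydrogen abstraction at the doubly allylic C6–H or radical attack on the conjugated enyne may erode the regioselectivity of the oxidation, and the γ-acidic C6–H of the enone may epimerise. The fallback sets out from 1 and installs the oxygen before the alkyne is made. Enzymatic C3 hydroxylation of 1 with a cytochrome P450 monooxygenase (engineered CYP102A1 variant, NADPH recycled with glucose dehydrogenase/glucose, O2, buffer pH 7.5) should give the 3,6-trans alcohol (3E)-4-[(1R,4R)-4-hydroxy-2,6,6-trimethylcyclohex-2-en-1-yl]but-3-en-2-one F1. Silylation (TBSCl, imidazole, DMF) would give the tert-butyldimethylsilyl ether F2. The conditions of step 1 would then lead, through the enol phosphate F3 (not isolated), to the silylated enyne F4, and Bu4NF in THF would come back to the route at 5.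

Step 12. Chemoselectivity may be lost through competing oxidation of the secondary ring allylic alcohol to the enone. The fallback sets out from 13 and protects the ring hydroxyl before the coupling. Silylation (TBSCl, imidazole, DMF) would give the tert-butyldimethylsilyl ether F6. Methylalumination as in step 11 would give the alkenylalane F7 (not isolated), and coupling with 21 under the conditions of step 11 would give the mono-silylated diol F8. MnO2 would then oxidise the only free alcohol to the silylated aldehyde F9, and HF·pyridine in THF/pyridine at 0 °C would remove the silyl group and come back to the route at 23.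

Step 11. Oxidative addition into the unactivated alkenyl chloride may be slow, leaving the alane to protodemetalate or homocouple. The fallback sets out from 13 and replaces the one-pot aluminium/zinc coupling by an isolated boron nucleophile. Alane 20 would be formed as in step 11 and trapped with 2-methoxy-4,4,5,5-tetramethyl-1,3,2-dioxaborolane to give, after aqueous work-up, the alkenylboronate (1S,4R)-4-[(1E,3E,5E,7E)-3,7-dimethyl-8-(4,4,5,5-tetramethyl-1,3,2-dioxaborolan-2-yl)octa-1,3,5,7-tetraen-1-yl]-3,5,5-trimethylcyclohex-2-en-1-ol F5. Suzuki–Miyaura coupling of F5 with 19 (Pd(OAc)2, SPhos, K3PO4, THF/H2O, 40 °C) would come back to the route at 22.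

Further compounds
F1 | step 2 | (3E)-4-[(1R,4R)-4-hydroxy-2,6,6-trimethylcyclohex-2-en-1-yl]but-3-en-2-one | CC1=C[C@H](O)CC(C)(C)[C@H]1/C=C/C(C)=O
F2 | step 2 | (3E)-4-[(1R,4R)-4-{[tert-butyl(dimethyl)silyl]oxy}-2,6,6-trimethylcyclohex-2-en-1-yl]but-3-en-2-one | CC1=C[C@H](O[Si](C)(C)C(C)(C)C)CC(C)(C)[C@H]1/C=C/C(C)=O
F3 | step 2 | (3E)-4-[(1R,4R)-4-{[tert-butyl(dimethyl)silyl]oxy}-2,6,6-trimethylcyclohex-2-en-1-yl]buta-1,3-dien-2-yl diethyl phosphate | CC1=C[C@H](O[Si](C)(C)C(C)(C)C)CC(C)(C)[C@H]1/C=C/C(=C)OP(=O)(OCC)OCC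
F4 | step 2 | {[(1R,4R)-4-[(1E)-but-1-en-3-yn-1-yl]-3,5,5-trimethylcyclohex-2-en-1-yl]oxy}(tert-butyl)dimethylsilane | CC1=C[C@H](O[Si](C)(C)C(C)(C)C)CC(C)(C)[C@H]1/C=C/C#C
F5 | step 11 | (1S,4R)-4-[(1E,3E,5E,7E)-3,7-dimethyl-8-(4,4,5,5-tetramethyl-1,3,2-dioxaborolan-2-yl)octa-1,3,5,7-tetraen-1-yl]-3,5,5-trimethylcyclohex-2-en-1-ol | CC1=C[C@@H](O)CC(C)(C)[C@H]1/C=C/C(C)=C/C=C/C(C)=C/B2OC(C)(C)C(C)(C)O2
F6 | step 12 | tert-butyl(dimethyl){[(1S,4R)-3,5,5-trimethyl-4-[(1E,3E,5E)-3-methylocta-1,3,5-trien-7-yn-1-yl]cyclohex-2-en-1-yl]oxy}silane | CC1=C[C@@H](O[Si](C)(C)C(C)(C)C)CC(C)(C)[C@H]1/C=C/C(C)=C/C=C/C#C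
F7 | step 12 | {(1E,3E,5E,7E)-8-[(1R,4S)-4-{[tert-butyl(dimethyl)silyl]oxy}-2,6,6-trimethylcyclohex-2-en-1-yl]-2,6-dimethylocta-1,3,5,7-tetraen-1-yl}dimethylalumane | CC1=C[C@@H](O[Si](C)(C)C(C)(C)C)CC(C)(C)[C@H]1/C=C/C(C)=C/C=C/C(C)=C/[Al](C)C
F8 | step 12 | (2E,4E,6E,8E,10E,12E,14E,16E)-17-[(1R,4S)-4-{[tert-butyl(dimethyl)silyl]oxy}-2,6,6-trimethylcyclohex-2-en-1-yl]-2,6,11,15-tetramethylheptadeca-2,4,6,8,10,12,14,16-octaen-1-ol | CC1=C[C@@H](O[Si](C)(C)C(C)(C)C)CC(C)(C)[C@H]1/C=C/C(C)=C/C=C/C(C)=C/C=C/C=C(C)/C=C/C=C(\C)CO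
F9 | step 12 | (2E,4E,6E,8E,10E,12E,14E,16E)-17-[(1R,4S)-4-{[tert-butyl(dimethyl)silyl]oxy}-2,6,6-trimethylcyclohex-2-en-1-yl]-2,6,11,15-tetramethylheptadeca-2,4,6,8,10,12,14,16-octaenal | CC1=C[C@@H](O[Si](C)(C)C(C)(C)C)CC(C)(C)[C@H]1/C=C/C(C)=C/C=C/C(C)=C/C=C/C=C(C)/C=C/C=C(\C)C=O
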